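# Luteolin 7-sulfate by way of a 3,5-diarylisoxazole: synthesis design

## The problem

Luteolin 7-sulfate (14) is a flavone: a phloroglucinol-type ring A is fused to the 4-pyranone ring C, and the catechol ring B sits on C2. The molecule is flat and has no stereocentre, so every difficulty is one of regiochemistry and of telling similar oxygens apart. Both benzene rings can be bought with their oxygens in place. The carbon work is therefore limited to the bridge C2–C3–C4 and the O1–C2 bond, with the carbonyl on the ring A side and the enol-ether carbon on the ring B side. Of four phenolic oxygens only O7 carries the sulfate. O7 and O4' are the two most acidic phenols and cannot be told apart without protection, whereas O5 is hydrogen-bonded to the C4 carbonyl and is the least reactive. The aryl sulfate monoester is the fragile group: it is lost in warm acid and does not tolerate Lewis acids, so it must come after all acid-mediated steps, and whatever protection remains must then leave under neutral conditions. What makes a short convergent plan possible is that C2–C3–C4(=O) is at the oxidation level of a 1,3-diketone, the unit that an isoxazole stores, with the ring oxygen on the future C4 and the nitrogen on the future C2. Ring A is also symmetric about the C4a–C7 axis, so either ortho oxygen can become O1 and ring C can close in only one way.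

## Retrosynthesis

**14 to 12.** The last bonds cut are the two benzyl–oxygen bonds of ring B, with 13 as the debenzylated sodium salt that is protonated to 14. Benzyl ethers are chosen because they survive chlorination, base, reductive N–O cleavage, methanolic acid and sulfation, and then leave under neutral hydrogenolysis, to which an aryl sulfate anion is inert. The forward step must cleave two benzyl ethers without saturating the C2–C3 double bond.

**12 to 11.** The O7–S bond is cut next. Sulfating free luteolin would not distinguish O7 from O4', so the sulfate goes on while ring B is still blocked. In 11 only O5 and O7 are free, and the hydrogen bond from O5 to the C4 carbonyl leaves O7 as the only reactive phenol. The forward step asks for mono-sulfation under mild basic conditions.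

**11 to 9.** Ring C is opened at O1–C2, with an amino group on C2 and the ring A phenols masked as methoxymethyl ethers. The enaminone 9 is preferred to the corresponding 1,3-diketone because it is the direct product of opening an isoxazole and needs no separate hydrolysis. One acid treatment removes the three acetals (giving 10), closes ring C and expels ammonia. The acid must leave the benzyl ethers alone, which methanolic HCl does.

**9 to 8.** Joining the nitrogen of 9 to the carbonyl oxygen gives the isoxazole 8. This changes a reactive vinylogous amide into an aromatic heterocycle that tolerates base, chromatography and storage and holds all fifteen skeletal carbons. The forward step is a reductive N–O cleavage that must spare benzyl ethers, which rules out catalytic hydrogenation at this stage.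

**8 to 7 and 3 (key cut).** In flavone numbering, the C2–C3 bond and the bond from C4 to the isoxazole oxygen are cut. This gives the ring B nitrile oxide 7 and the ring A arylacetylene 3, and 7 goes back through the hydroximoyl chloride 6 to the aldoxime 5.
- Against the C3–C4 acylation of a 2,4,6-trioxygenated acetophenone enolate: that route needs strong base on a hindered ketone.
- Against the C2–C3 aldol to a chalcone: that route needs a later oxidation and risks aurone formation.
- The cycloaddition makes the carbon–carbon bond under nearly neutral conditions, delivers the bridge at the correct oxidation level, and reduces both halves to benzaldehydes.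
- It must give the 3,5- and not the 3,4-disubstituted isoxazole.

**3 to 1 and 5 to 4.** The alkyne 3 comes from aldehyde 2 by a one-carbon homologation (C–C triple bond cut back to the formyl group), and 2 from commercial 1 by acetal protection of the three phenols. The oxime 5 comes from commercial 4 by oximation. Both fragments are one or two steps from catalogue benzaldehydes, and none of these steps bears on selectivity.

## Roads not taken

**Alternative 1:** Ring B is built, not bought. The cut runs through C1'–C2' and C5'–C6'. The terminal alkyne of 5,7-bis(benzyloxy)-2-ethynyl-4H-chromen-4-one A2 would add 2,3-bis(tert-butyldimethylsilyloxy)buta-1,3-diene A3 in a [4+2] cycloaddition to give the cyclohexa-1,4-diene A1, and a dehydrogenation would then be needed to reach the aromatic catechol.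
- Merits: the diene is symmetric, so regiochemistry is not an issue. The silyl ethers on ring B could be removed by fluoride after sulfation, so no hydrogen would meet the sulfate. That is a real advantage over the benzyl ethers used here.
- Weak points: it constructs a benzene ring that comes for nothing in 4. It adds an oxidation step. A2 itself takes several steps to make. The chromone C2–C3 bond is a second electrophilic site beside the alkyne. The bis(silyloxy)diene is hydrolytically labile. The ring A benzyl ethers must still be hydrogenolysed before sulfation.
- Comparison: the route is several steps longer. Against its fluoride endgame the chosen plan sets a hydrogenolysis of a kind that is well established on aryl sulfate salts.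

**Alternative 2:** Ring A is closed last by a polyketide-type folding, with the cut at C4a–C5. Methyl 4-{6-[3,4-bis(benzyloxy)phenyl]-4-oxo-4H-pyran-2-yl}-3-oxobutanoate A5 would, under a magnesium alkoxide, acylate its pyranone carbon C4a on the terminal ester and aromatise to 3',4'-bis(benzyloxy)-5,7-dihydroxyflavone A4. A4 is the same compound as 11, so the endgame would be shared.
- Merits: ring A needs no protecting groups and no N–O cleavage, and the idea mirrors biosynthesis. In these respects it is better than the chosen plan if the folding works.
- Weak points: A5 has to be assembled by stepwise acylation of a pyranone side chain through polyanions. The tricarbonyl chain can close in aldol fashion instead of Claisen fashion. Alkoxide can open the pyranone by conjugate addition. The mode of folding depends strongly on the metal and is hard to predict.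
- Comparison: the chosen plan reaches the same compound in six steps (five in the longest line) from two benzaldehydes, each step a standard transformation. It pays for that reliability with the placing and removal of the acetal ethers.

**Alternative 3:** Ring C is closed at C4–C4a by intramolecular Friedel–Crafts acylation. The activated carboxyl group of (Z)-3-[3,5-bis(benzyloxy)phenoxy]-3-[3,4-bis(pivaloyloxy)phenyl]acrylic acid A7 would attack the position ortho to the ether oxygen to give 5,7-bis(benzyloxy)-3',4'-bis(pivaloyloxy)flavone A6.
- Merits: the aryloxy ring is symmetric and strongly activated, so both ortho positions are equivalent. The pivalates deactivate ring B and could be removed by mild base after sulfation, again sparing the sulfate a hydrogenation. The step count is comparable to the chosen plan.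
- Weak points: A7 must have the carboxyl group cis to the aryloxy group, and phenol addition to an arylpropiolate does not guarantee that geometry. Freeing the acid beside aryl pivalates is not selective. Strongly acidic acylation media endanger benzyl ethers on a phloroglucinol ring (cleavage and C-benzylation). The ring A benzyl ethers must still be removed before sulfation.
- Comparison: about equal in length and better in its last deprotection. The chosen plan sets against it a carbon–carbon bond formation under nearly neutral conditions, no alkene geometry to control, and no strong acid while benzyl ethers sit on an electron-rich ring.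

Key step: step 4

Assumption: the target is taken as the free hydrogen sulfate as drawn. Because aryl hydrogen sulfates hydrolyse on standing in acid, the sulfate is carried as its sodium salt and protonated only at the very end, in the cold.

## Route

Step 1
Reactants: 1 2,4,6-trihydroxybenzaldehyde
Product: 2 2,4,6-tris(methoxymethoxy)benzaldehyde
Conditions: NaH, MOMCl, DMF, 0 °C to rt
Reagents that add atoms: chloromethyl methyl ether, COCCl
Why: O-alkylation of the phenoxides with a hard chloromethyl ether (MOM protection); NaH is used because the two ortho hydroxyls are hydrogen-bonded to the formyl group and react poorly with amine bases. The acetal ethers withstand base and reduction and fall off in the acid step that closes ring C.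

Step 2
Reactants: 2 2,4,6-tris(methoxymethoxy)benzaldehyde
Product: 3 2-ethynyl-1,3,5-tris(methoxymethoxy)benzene
Conditions: dimethyl (1-diazo-2-oxopropyl)phosphonate, K2CO3, MeOH–THF, 0 °C to rt
Reagents that add atoms: dimethyl (1-diazo-2-oxopropyl)phosphonate, COP(=O)(OC)C(=[N+]=[N-])C(C)=O
Why: Ohira–Bestmann homologation: methanolysis releases the diazomethylphosphonate anion, which olefinates the aldehyde; loss of N2 and a 1,2-hydrogen shift of the alkylidene carbene give the terminal alkyne. The mild carbonate medium leaves the acetal ethers untouched.

Step 3
Reactants: 4 3,4-bis(benzyloxy)benzaldehyde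
Product: 5 (E)-3,4-bis(benzyloxy)benzaldehyde oxime
Conditions: NH2OH·HCl, NaOAc, EtOH–H2O, rt
Reagents that add atoms: hydroxylamine hydrochloride, Cl.NO
Why: Acetate-buffered condensation of an aryl aldehyde with hydroxylamine (oxime formation); the E isomer with OH anti to the aryl group is the thermodynamic product, and the geometry is in any case lost when the nitrile oxide forms.

Step 4
Reactants: 5 (E)-3,4-bis(benzyloxy)benzaldehyde oxime; 3 2-ethynyl-1,3,5-tris(methoxymethoxy)benzene
Product: 8 3-[3,4-bis(benzyloxy)phenyl]-5-[2,4,6-tris(methoxymethoxy)phenyl]isoxazole, via hydroximoyl chloride 6 (not isolated), via nitrile oxide 7 (not isolated)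
Conditions: 5 (1.5 equiv), NCS, DMF, rt; then 3, Et3N (slow addition), CH2Cl2, 0 °C to rt
Reagents that add atoms: none
Why: NCS chlorinates the aldoxime carbon of 5 to give hydroximoyl chloride 6, and slow addition of Et3N removes HCl to release nitrile oxide 7 at a low stationary concentration beside alkyne 3. Compound 7 and the terminal alkyne then combine in a concerted, asynchronous Huisgen [3+2] cycloaddition that forms the bond from the nitrile oxide carbon to the terminal alkyne carbon (future C2–C3) and the bond from the dipole oxygen to the internal alkyne carbon (future C4–O); the closest known reaction type is the union of an aryl nitrile oxide with a terminal arylacetylene to a 3,5-diarylisoxazole. The five-membered ring is closed intermolecularly as a cycloadduct, both new sigma bonds arising in one step from a three-atom and a two-atom component, and it is aromatic as formed, so no oxidation follows. No stereocentre is created. The selectivity required is regiochemical, 3,5- against 3,4-disubstitution: the electron-rich arylacetylene has its larger HOMO coefficient on the unsubstituted terminal carbon, which pairs with the carbon end of the dipole, and the doubly ortho-substituted aryl group keeps the bulkier dipole terminus away from the internal carbon, so electronic and steric effects both point to 8. Dimerisation of 7 to the furoxan is held back by its slow release and by the excess of 5, and ring chlorination of the electron-rich arenes is avoided by finishing the chlorination before 3 is added. Benzyl and acetal ethers are inert to triethylamine and its hydrochloride at room temperature.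

Step 5
Reactants: 8 3-[3,4-bis(benzyloxy)phenyl]-5-[2,4,6-tris(methoxymethoxy)phenyl]isoxazole
Product: 9 (Z)-3-amino-3-[3,4-bis(benzyloxy)phenyl]-1-[2,4,6-tris(methoxymethoxy)phenyl]prop-2-en-1-one
Conditions: Mo(CO)6, MeCN–H2O, 80 °C
Reagents that add atoms: none
Why: Reductive N–O cleavage of an isoxazole by Mo(CO)6 and water: zerovalent molybdenum binds the ring nitrogen and inserts into the weak N–O bond, and water then releases the vinylogous amide, held in the Z form by an N–H to carbonyl hydrogen bond. Benzyl and acetal ethers are inert to this reagent, unlike under catalytic hydrogenation.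

Step 6
Reactants: 9 (Z)-3-amino-3-[3,4-bis(benzyloxy)phenyl]-1-[2,4,6-tris(methoxymethoxy)phenyl]prop-2-en-1-one
Product: 11 2-[3,4-bis(benzyloxy)phenyl]-5,7-dihydroxy-4H-chromen-4-one (3',4'-bis(benzyloxy)-5,7-dihydroxyflavone), via trihydroxy enaminone 10 (not isolated)
Conditions: conc. HCl, MeOH–THF, 60 °C
Reagents that add atoms: none
Why: Acid-catalysed acetal cleavage frees the three phenols, and an ortho phenol then adds to C2 of the protonated vinylogous amide and expels ammonia (addition–elimination closing the six-membered ring C), the enaminone counterpart of the cyclodehydration of ortho-hydroxyaryl 1,3-diketones. Ring A is symmetric, so only one flavone can form; partial hydrolysis to the diketone leads to the same product; methanol traps the released formaldehyde unit as its dimethyl acetal; benzyl ethers are stable to methanolic HCl at this temperature.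

Step 7
Reactants: 11 2-[3,4-bis(benzyloxy)phenyl]-5,7-dihydroxy-4H-chromen-4-one
Product: 12 sodium 2-[3,4-bis(benzyloxy)phenyl]-5-hydroxy-4-oxo-4H-chromen-7-yl sulfate
Conditions: SO3·pyridine, pyridine, 0 °C to rt; then aq. NaHCO3
Reagents that add atoms: sulfur trioxide pyridine complex, O=S(=O)([O-])[n+]1ccccc1; sodium hydrogen carbonate, [Na+].OC(=O)[O-]
Why: O-sulfation of a phenol with an amine–sulfur trioxide complex; the 5-hydroxyl is locked in a hydrogen bond to the C4 carbonyl and is flanked by it, so only O7 reacts, while ring B is blocked as benzyl ethers. The hydrogen carbonate quench gives the stable sodium salt.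

Step 8
Reactants: 12 sodium 2-[3,4-bis(benzyloxy)phenyl]-5-hydroxy-4-oxo-4H-chromen-7-yl sulfate
Product: 14 luteolin 7-sulfate (2-(3,4-dihydroxyphenyl)-5-hydroxy-4-oxo-4H-chromen-7-yl hydrogen sulfate), via sodium luteolin 7-sulfate 13 (not isolated)
Conditions: H2 (1 atm), 10% Pd/C, MeOH–THF, rt; then 1 M HCl (1 equiv), 0 °C, desalting on C18 silica
Reagents that add atoms: none
Why: Hydrogenolysis of benzyl aryl ethers over Pd/C; aryl sulfate anions are inert to these conditions, and the conjugated C2–C3 double bond of a flavone is reduced much more slowly than benzyl ethers are cleaved at atmospheric pressure. Cold stoichiometric protonation and immediate reversed-phase desalting should deliver the free hydrogen sulfate.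

## Compound list

1 | 2,4,6-trihydroxybenzaldehyde | O=Cc1c(O)cc(O)cc1O | starting material
2 | 2,4,6-tris(methoxymethoxy)benzaldehyde | COCOc1cc(OCOC)c(C=O)c(OCOC)c1 | intermediate
3 | 2-ethynyl-1,3,5-tris(methoxymethoxy)benzene | C#Cc1c(OCOC)cc(OCOC)cc1OCOC | intermediate
4 | 3,4-bis(benzyloxy)benzaldehyde | O=Cc1ccc(OCc2ccccc2)c(OCc2ccccc2)c1 | starting material
5 | (E)-3,4-bis(benzyloxy)benzaldehyde oxime | O/N=C/c1ccc(OCc2ccccc2)c(OCc2ccccc2)c1 | intermediate
6 | (Z)-3,4-bis(benzyloxy)-N-hydroxybenzimidoyl chloride (hydroximoyl chloride) | N(/O)=C(/Cl)c1ccc(OCc2ccccc2)c(OCc2ccccc2)c1 | intermediate (not isolated)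
7 | 3,4-bis(benzyloxy)benzonitrile oxide | [O-][N+]#Cc1ccc(OCc2ccccc2)c(OCc2ccccc2)c1 | intermediate (not isolated)
8 | 3-[3,4-bis(benzyloxy)phenyl]-5-[2,4,6-tris(methoxymethoxy)phenyl]isoxazole | COCOc1cc(OCOC)c(-c2cc(-c3ccc(OCc4ccccc4)c(OCc4ccccc4)c3)no2)c(OCOC)c1 | intermediate
9 | (Z)-3-amino-3-[3,4-bis(benzyloxy)phenyl]-1-[2,4,6-tris(methoxymethoxy)phenyl]prop-2-en-1-one | C(/C(=O)c1c(OCOC)cc(OCOC)cc1OCOC)=C(/N)c1ccc(OCc2ccccc2)c(OCc2ccccc2)c1 | intermediate
10 | (Z)-3-amino-3-[3,4-bis(benzyloxy)phenyl]-1-(2,4,6-trihydroxyphenyl)prop-2-en-1-one | C(/C(=O)c1c(O)cc(O)cc1O)=C(/N)c1ccc(OCc2ccccc2)c(OCc2ccccc2)c1 | intermediate (not isolated)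
11 | 2-[3,4-bis(benzyloxy)phenyl]-5,7-dihydroxy-4H-chromen-4-one | O=c1cc(-c2ccc(OCc3ccccc3)c(OCc3ccccc3)c2)oc2cc(O)cc(O)c12 | intermediate
12 | sodium 2-[3,4-bis(benzyloxy)phenyl]-5-hydroxy-4-oxo-4H-chromen-7-yl sulfate | O=c1cc(-c2ccc(OCc3ccccc3)c(OCc3ccccc3)c2)oc2cc(OS(=O)(=O)[O-])cc(O)c12.[Na+] | intermediate
13 | sodium 2-(3,4-dihydroxyphenyl)-5-hydroxy-4-oxo-4H-chromen-7-yl sulfate (sodium luteolin 7-sulfate) | O=c1cc(-c2ccc(O)c(O)c2)oc2cc(OS(=O)(=O)[O-])cc(O)c12.[Na+] | intermediate (not isolated)
14 | luteolin 7-sulfate, 2-(3,4-dihydroxyphenyl)-5-hydroxy-4-oxo-4H-chromen-7-yl hydrogen sulfate | O=c1cc(-c2ccc(O)c(O)c2)oc2cc(OS(=O)(=O)O)cc(O)c12 | target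

## Step count and least certain steps

Total: 8 steps. Longest linear sequence: 7 steps (steps 1, 2, 4, 5, 6, 7, 8 from 1); the ring B branch contributes step 3.

**Step 4 (key step).** The most likely failure is dimerisation of the nitrile oxide to the furoxan outrunning the cycloaddition, because the alkyne of 3 is flanked by two ortho acetal ethers. A second danger is chlorination of the electron-rich rings if the chlorinating agent is still present when 3 is added. The fallback makes the same isoxazole by condensation instead of cycloaddition and sets out from 3 and 4. Deprotonation of 3 with n-BuLi (THF, −78 °C) and addition to aldehyde 4 should give racemic 1-[3,4-bis(benzyloxy)phenyl]-3-[2,4,6-tris(methoxymethoxy)phenyl]prop-2-yn-1-ol F1. MnO2 in CH2Cl2 should oxidise it to 1-[3,4-bis(benzyloxy)phenyl]-3-[2,4,6-tris(methoxymethoxy)phenyl]prop-2-yn-1-one F2. Hydroxylamine hydrochloride with NaOAc in hot ethanol should condense at the ketone, and the oxime oxygen should then close onto the alkyne carbon that bears ring A, which brings the route back at 8. The buffered medium and the hindered, electron-rich aryl group on the alkyne terminus disfavour the conjugate-addition pathway that would reverse the positions of nitrogen and oxygen.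

**Step 2.** The most likely failure is slow or incomplete olefination: the formyl group of 2 lies between two ortho alkoxy groups and is deactivated by three donor oxygens, so the diazophosphonate anion may decompose before it adds. The fallback is a Corey–Fuchs sequence from 2. CBr4, PPh3 and Et3N in CH2Cl2 at 0 °C should give 2-(2,2-dibromovinyl)-1,3,5-tris(methoxymethoxy)benzene F3. Two equivalents of n-BuLi in THF at −78 °C should then effect bromine–lithium exchange, rearrangement of the carbenoid and, after protonation, return the route at 3.

**Step 7.** The most likely failures are incomplete sulfation of the poorly soluble diol and loss of material when the salt is separated from inorganic sulfate; forcing the reaction risks the onset of sulfation at O5. The fallback uses a protected sulfate and sets out from 11. 2,2,2-Trichloroethyl chlorosulfate with Et3N and DMAP in THF should give the neutral diester 2-[3,4-bis(benzyloxy)phenyl]-5-hydroxy-4-oxo-4H-chromen-7-yl 2,2,2-trichloroethyl sulfate F4, which can be purified on silica and its site of attachment checked. Zinc dust and ammonium formate in methanol, with NaHCO3 in the work-up, should remove the trichloroethyl group by reductive fragmentation and return the route at 12.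

**Step 8.** The most likely failures are a stalled hydrogenolysis, through inhibition of the catalyst by traces of pyridine and sulfur species from step 7, followed by saturation of the C2–C3 double bond if pressure or time is raised, and hydrolysis of the sulfate during the final protonation. The fallback moves the hydrogenolysis in front of the sulfation and lets acetates do the work of the benzyl ethers; it sets out from 11 and returns at 13.
- Hydrogenolysis of 11 (H2, Pd/C, MeOH–THF) should give luteolin F5.
- Ac2O in pyridine should give 5,7,3',4'-tetra-O-acetylluteolin F6.
- Thiophenol and imidazole in N-methylpyrrolidone at 0 °C should remove only the most electrophilic 7-acetate to give 5,3',4'-tri-O-acetylluteolin F7.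
- SO3·pyridine followed by NaHCO3 should give sodium 5,3',4'-tri-O-acetylluteolin 7-sulfate F8.
- NaOMe in methanol at 0 °C under argon, then neutralisation, should cleave the three acetates and return the route at 13, which is protonated to 14 as in step 8.

## Further compounds

F1 | step 4 | rac-1-[3,4-bis(benzyloxy)phenyl]-3-[2,4,6-tris(methoxymethoxy)phenyl]prop-2-yn-1-ol | OC(C#Cc1c(OCOC)cc(OCOC)cc1OCOC)c1ccc(OCc2ccccc2)c(OCc2ccccc2)c1
F2 | step 4 | 1-[3,4-bis(benzyloxy)phenyl]-3-[2,4,6-tris(methoxymethoxy)phenyl]prop-2-yn-1-one | O=C(C#Cc1c(OCOC)cc(OCOC)cc1OCOC)c1ccc(OCc2ccccc2)c(OCc2ccccc2)c1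
F3 | step 2 | 2-(2,2-dibromovinyl)-1,3,5-tris(methoxymethoxy)benzene | BrC(Br)=Cc1c(OCOC)cc(OCOC)cc1OCOC
F4 | step 7 | 2-[3,4-bis(benzyloxy)phenyl]-5-hydroxy-4-oxo-4H-chromen-7-yl 2,2,2-trichloroethyl sulfate | O=c1cc(-c2ccc(OCc3ccccc3)c(OCc3ccccc3)c2)oc2cc(OS(=O)(=O)OCC(Cl)(Cl)Cl)cc(O)c12
F5 | step 8 | luteolin, 2-(3,4-dihydroxyphenyl)-5,7-dihydroxy-4H-chromen-4-one | O=c1cc(-c2ccc(O)c(O)c2)oc2cc(O)cc(O)c12
F6 | step 8 | 5,7,3',4'-tetra-O-acetylluteolin | CC(=O)Oc1cc(OC(C)=O)c2c(=O)cc(-c3ccc(OC(C)=O)c(OC(C)=O)c3)oc2c1
F7 | step 8 | 5,3',4'-tri-O-acetylluteolin (7-hydroxyl free) | CC(=O)Oc1ccc(-c2cc(=O)c3c(OC(C)=O)cc(O)cc3o2)cc1OC(C)=O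
F8 | step 8 | sodium 5,3',4'-tri-O-acetylluteolin 7-sulfate | CC(=O)Oc1ccc(-c2cc(=O)c3c(OC(C)=O)cc(OS(=O)(=O)[O-])cc3o2)cc1OC(C)=O.[Na+]
A1 | alternative 1 | 5,7-bis(benzyloxy)-2-[4,5-bis(tert-butyldimethylsilyloxy)cyclohexa-1,4-dien-1-yl]-4H-chromen-4-one | CC(C)(C)[Si](C)(C)OC1=C(O[Si](C)(C)C(C)(C)C)CC(c2cc(=O)c3c(OCc4ccccc4)cc(OCc4ccccc4)cc3o2)=CC1
A2 | alternative 1 | 5,7-bis(benzyloxy)-2-ethynyl-4H-chromen-4-one | C#Cc1cc(=O)c2c(OCc3ccccc3)cc(OCc3ccccc3)cc2o1
A3 | alternative 1 | 2,3-bis(tert-butyldimethylsilyloxy)buta-1,3-diene | C=C(O[Si](C)(C)C(C)(C)C)C(=C)O[Si](C)(C)C(C)(C)C
A4 | alternative 2 | 3',4'-bis(benzyloxy)-5,7-dihydroxyflavone | O=c1cc(-c2ccc(OCc3ccccc3)c(OCc3ccccc3)c2)oc2cc(O)cc(O)c12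
A5 | alternative 2 | methyl 4-{6-[3,4-bis(benzyloxy)phenyl]-4-oxo-4H-pyran-2-yl}-3-oxobutanoate | COC(=O)CC(=O)Cc1cc(=O)cc(-c2ccc(OCc3ccccc3)c(OCc3ccccc3)c2)o1
A6 | alternative 3 | 5,7-bis(benzyloxy)-3',4'-bis(pivaloyloxy)flavone | O=c1cc(-c2ccc(OC(=O)C(C)(C)C)c(OC(=O)C(C)(C)C)c2)oc2cc(OCc3ccccc3)cc(OCc3ccccc3)c12
A7 | alternative 3 | (Z)-3-[3,5-bis(benzyloxy)phenoxy]-3-[3,4-bis(pivaloyloxy)phenyl]acrylic acid | C(/C(=O)O)=C(/Oc1cc(OCc2ccccc2)cc(OCc2ccccc2)c1)c1ccc(OC(=O)C(C)(C)C)c(OC(=O)C(C)(C)C)c1
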